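## Structural features

The target is a 2,3-trans-dihydroflavonol: a chroman-4-one (ring C) fused to a phloroglucinol-type ring A, with a 4-hydroxyphenyl ring B on C2. C2 and C3 are neighbouring stereocentres, both R, with the aryl group and the C3 hydroxyl trans on the ring; this is the anti arrangement in the open C4–C3–C2 chain. Ring A has free hydroxyls at C5 and C7 and, between them at C6, a 2-methylbut-3-en-2-yl group whose quaternary carbon is bonded directly to the arene. The fragile parts are:

- the α-hydroxy-β-aryloxy ketone of ring C, which base can open at O1–C2 (through the C3 enolate or a ring B quinone methide), scrambling both centres, and which air oxidises to the flavonol;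
- the terminal vinyl group, which rules out hydrogenation and which acid can close onto a neighbouring phenol;
- the electron-rich phenols.

The real difficulty is to set C2 and C3 in the absolute sense on a skeleton that racemises easily, and to place the side chain at C6 rather than C8. The key step uses the substitution pattern of C3: it carries H, one oxygen, the C4 acyl carbon and C2, which is what the carbene carbon of an aryl diazomethyl ketone becomes after capture of an alcohol and then an aldehyde. C2 is then the carbonyl carbon of a ring B aldehyde, and a fluorine on C8a of ring A keeps the place of O1.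

## Logic of the disconnections

20 to 19 to 18. The three aryl ester C–O bonds and the benzylic C–O bond on O3 are cut. The phenols must be esters for the carbene and ring-closure steps, and O3 must be an ether so that only the C2 oxygen can arylate. The gain is a fully masked ring system with no acidic or oxidisable phenol. The demand is that the ether leaves oxidatively while the phenols are still acylated, and that the final ester cleavage is short, cold and oxygen-free.

18 to 17. The O1–C8a bond is cut. Forming this aryl–oxygen bond from the C2 hydroxyl does not touch the C2–O bond, so both centres of 17 pass unchanged into the ring. Ring C opens to an acyclic aldol. The demand is an electron-poor ring A with fluoride ortho to the ketone, and an alkoxide that cyclises faster than it undergoes retro-aldol cleavage.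

17 to 12, 14 and 15. The C2–C3 bond and the C3–O bond are cut. This splits the molecule into three pieces of similar size and puts the creation of both stereocentres into one step. The demand is anti and absolute control from the catalyst pair, and no donor in 12 that could trap the carbenoid internally.

12 to 10 to 9. The C4–C3 bond (acyl carbon to diazomethyl carbon) is cut, and the acid is taken back to the aldehyde. The gain is an arene with a single one-carbon substituent. The demand is that both phenols are acylated before oxidation, and that the oxidation spares the vinyl group.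

9 to 8 to 6 to 4 and 5. The aryl C6–C(quaternary) bond is cut and reconnected as an O–CH2 ether bond (retro [3,3] shift), after removal of one ester. The ether is placed on the oxygen next to the formyl group, so the only free ortho position is the carbon between the two oxygens. On 1 itself the allyl unit could also migrate to the carbon beside fluorine, and a meta fluorine is expected to favour that position. The gain is two simple pieces, 4 and 5. The demand is heat, and tautomerisation of the dienone faster than a second shift to the para carbon.

4 to 3 to 1. One ester C–O bond and the aryl–CHO bond are cut. This leads back to symmetrical 1. The demand is formylation para to one hydroxyl and beside fluorine, and acylation of only the unchelated hydroxyl.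

14 to 13. The aryl ester C–O bond is cut. The ester keeps the aldehyde electrophilic and is removed with the ring A esters at the end.

## Other disconnections considered

Alternative 1: The cut is O1–C8a together with C4a–C4.

- Forward key step: CsF acts on 3,5-bis(methoxymethoxy)-4-(2-methylbut-3-en-2-yl)-2-(trimethylsilyl)phenyl trifluoromethanesulfonate A2 to release 3,5-bis(methoxymethoxy)-4-(2-methylbut-3-en-2-yl)benzyne A4. The C2 alkoxide of methyl (2R,3R)-2-[(tert-butyldimethylsilyl)oxy]-3-hydroxy-3-[4-(methoxymethoxy)phenyl]propanoate A3 adds at C8a, and the aryl anion left at C4a attacks the ester to give (2R,3R)-3-O-(tert-butyldimethylsilyl)-5,7,4'-tris-O-(methoxymethyl)-6-(2-methylbut-3-en-2-yl)aromadendrin A1.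
- In its favour: ring C and two skeletal bonds form in one step. The alkoxy group on C5 polarises the strained bond so that attack at the distal carbon C8a is the expected one. The stereocentres come from a building block, so the key step needs no asymmetric catalyst. On this last point it is the better plan, because the chosen key step must create both centres by a reaction without direct precedent. On retention at C2 during O1–C8a formation the two plans are equal.
- Against it here: A2 is a penta-substituted arene that already needs the side chain in place. A3 is an anti, differentially protected diol, which needs a (Z)-cinnamate dihydroxylation or an inversion and then a regioselective silylation. In the flask, silyl migration from O3 to O2, retro-aldol cleavage, and protonation of the aryl anion before acylation all compete. The acetal groups must finally be removed with acid beside the vinyl group.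
- Comparison: the ring-oxygen bond is the same and one more bond is made. The mechanism is a polar addition–acylation instead of carbenoid and ylide chemistry. The key step does more, but A2 and A3 would probably cost more steps than 12 and 14.

Alternative 2: The cut is at the quaternary carbon, at its bonds to one methyl and to the vinyl group.

- Forward key step: MeMgBr adds to the ketone of 2-acetyl-3,5-bis(methoxymethoxy)phenyl tert-butyl carbonate A6. The carbonate shifts to the new alkoxide and is lost, giving 3,5-bis(methoxymethoxy)-6-(propan-2-ylidene)cyclohexa-2,4-dien-1-one A7. CH2=CHMgBr adds to its exocyclic carbon to give 3,5-bis(methoxymethoxy)-2-(2-methylbut-3-en-2-yl)phenol A5.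
- In its favour: the position of the side chain is fixed by where the acetyl group sits on a cheap phloroglucinol ketone. There is no regiochemical question, no heating and no competing shift. On the side chain it is the better plan, since the chosen route's rearrangement must outrun a shift to the para carbon.
- Against it here: A7 can lose a methyl hydrogen by a 1,5-shift before the second Grignard reagent arrives. A5 has no fluorine, and its free phenol lies next to the side chain; closing ring C through that oxygen would give the 8-substituted series, so the protecting groups must be re-sorted. Ring C and both stereocentres are still to be built.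
- Comparison: structurally it solves only C6. The mechanism is an ionic cascade instead of a sigmatropic shift. Locally it is one flask against two steps, but as the basis of a whole route it is longer, and it cannot supply the fluorinated ring A that the chosen ring closure needs.

Alternative 3: The cut is C4a–C4, C4–C3 and O1–C2.

- Forward key step: PdCl2(PPh3)2 (a divalent palladium precatalyst, reduced in the flask to zerovalent palladium), carbon monoxide and an amine join 2-iodo-3,5-bis(methoxymethoxy)-4-(2-methylbut-3-en-2-yl)phenol A9 and 1-ethynyl-4-(methoxymethoxy)benzene A10 to 1-[2-hydroxy-4,6-bis(methoxymethoxy)-5-(2-methylbut-3-en-2-yl)phenyl]-3-[4-(methoxymethoxy)phenyl]prop-2-yn-1-one A11. The phenol closes 6-endo to 5,7,4'-tris-O-(methoxymethyl)-6-(2-methylbut-3-en-2-yl)apigenin A8.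
- In its favour: three skeletal bonds and ring C form in one convergent step of a well-established reaction type. In bond count and convergence it is better than the chosen key step, which forms two bonds and no ring.
- Against it here: A8 is flat at C2 and C3. The target would then need an enantioselective 1,4-reduction that leaves the vinyl group alone (hydrogenation is excluded), followed by a trans-selective C3 hydroxylation through an enolate that can open the ring. 5-exo closure to the aurone skeleton competes. The iodide is flanked by oxygen substituents, and A9 has the same side-chain placement problem.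
- Comparison: it sets no stereocentre where the chosen step sets two. The mechanism is carbonylative cross-coupling with toxic gas, against carbenoid chemistry. It is shorter to the ring system but longer and less certain to the target.

Key step: step 9

Assumption: the facial preference of the chiral phosphoric acid in step 9 cannot be predicted for this substrate class; the acid meant is whichever antipode leads to the (2R,3R) adduct 17.

Remark on the structures: the names, SMILES and descriptors of 12, 17 and 20 were checked against each other. The anti adduct (2R,3R)-17 has the same spatial arrangement at both centres as (2R,3R)-20, and closure at O1–C8a changes neither descriptor, so no structure needed correction.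

Remark on the design: two points of the approach to 12 are arranged for safety. The allyl ether is placed on the chelated oxygen of 4, and both phenols are acylated before the aldehyde is oxidised.

## Route

Step 1
Reactants: 1 5-fluorobenzene-1,3-diol
Product: 3 2-fluoro-4,6-dihydroxybenzaldehyde, via iminium chloride 2 (not isolated)
Conditions: POCl3, DMF, MeCN, −15 °C → rt; then H2O, 50 °C
Reagents that add atoms: N,N-dimethylformamide, CN(C)C=O; water, O
Why: Vilsmeier–Haack formylation; the chloroiminium ion attacks the carbon para to one hydroxyl and ortho to the other, which is the carbon beside fluorine, while the position between the two hydroxyls is more crowded; hydrolysis of 2 gives the aldehyde.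

Step 2
Reactants: 3 2-fluoro-4,6-dihydroxybenzaldehyde
Product: 4 3-fluoro-4-formyl-5-hydroxyphenyl pivalate
Conditions: t-BuCOCl (1.05 equiv), Et3N, CH2Cl2, −20 → 0 °C
Reagents that add atoms: pivaloyl chloride, CC(C)(C)C(=O)Cl
Why: Esterification; the hydroxyl next to the formyl group is held in a hydrogen bond, so the para hydroxyl, which is more acidic and more nucleophilic, is acylated selectively at low temperature.

Step 3
Reactants: 4 3-fluoro-4-formyl-5-hydroxyphenyl pivalate; 5 1-bromo-3-methylbut-2-ene
Product: 6 3-fluoro-4-formyl-5-[(3-methylbut-2-en-1-yl)oxy]phenyl pivalate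
Conditions: K2CO3, DMF, rt
Reagents that add atoms: none
Why: Williamson ether synthesis on the remaining chelated phenol; the phenoxide displaces bromide at the primary carbon (SN2), and the hindered pivalate tolerates carbonate in dry DMF.

Step 4
Reactants: 6 3-fluoro-4-formyl-5-[(3-methylbut-2-en-1-yl)oxy]phenyl pivalate
Product: 8 5-fluoro-4-formyl-3-hydroxy-2-(2-methylbut-3-en-2-yl)phenyl pivalate, via ortho-dienone 7 (not isolated)
Conditions: PhNEt2, 190 °C, argon
Reagents that add atoms: none
Why: Aromatic Claisen rearrangement; the other ortho position bears the formyl group, so the [3,3] shift can deliver the inverted allyl unit only to the carbon between the two oxygens, and the amine solvent speeds tautomerisation of 7 to the chelated phenol so that it competes with a further Cope shift; the flanking ester and the chelation of the new phenol suppress the abnormal Claisen pathway and ring closure onto the vinyl group.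

Step 5
Reactants: 8 5-fluoro-4-formyl-3-hydroxy-2-(2-methylbut-3-en-2-yl)phenyl pivalate
Product: 9 2-fluoro-5-(2-methylbut-3-en-2-yl)-4,6-bis(pivaloyloxy)benzaldehyde
Conditions: t-BuCOCl, Et3N, 4-(dimethylamino)pyridine (cat.), CH2Cl2, 0 → 40 °C
Reagents that add atoms: pivaloyl chloride, CC(C)(C)C(=O)Cl
Why: Acylation of a hindered, chelated phenol through the acylpyridinium ion; there is no enolisable position, so forcing conditions are tolerated.

Step 6
Reactants: 9 2-fluoro-5-(2-methylbut-3-en-2-yl)-4,6-bis(pivaloyloxy)benzaldehyde
Product: 10 2-fluoro-5-(2-methylbut-3-en-2-yl)-4,6-bis(pivaloyloxy)benzoic acid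
Conditions: NaClO2, NaH2PO4, 2-methyl-2-butene, t-BuOH/H2O, 0 °C → rt
Reagents that add atoms: sodium chlorite, [Na+].[O-]Cl=O
Why: Pinnick oxidation; chlorous acid adds to the aldehyde and fragments to the acid, the trisubstituted scavenger alkene takes up the hypochlorous acid far faster than the monosubstituted vinyl group, and with both phenols acylated the ring is not chlorinated.

Step 7
Reactants: 10 2-fluoro-5-(2-methylbut-3-en-2-yl)-4,6-bis(pivaloyloxy)benzoic acid
Product: 12 2-diazo-1-[2-fluoro-5-(2-methylbut-3-en-2-yl)-4,6-bis(pivaloyloxy)phenyl]ethanone, via acid chloride 11 (not isolated)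
Conditions: (COCl)2, N,N-dimethylformamide (cat.), CH2Cl2, 0 °C → rt; evaporate; Me3SiCHN2 (2.2 equiv), THF/MeCN, 0 °C → rt
Reagents that add atoms: oxalyl chloride, O=C(Cl)C(=O)Cl (chlorine of 11 only); (trimethylsilyl)diazomethane, C[Si](C)(C)C=[N+]=[N-]
Why: Acid chloride formation followed by C-acylation of the silylated diazomethane and chloride-induced loss of the silyl group (the first stage of an Arndt–Eistert sequence); no base is present, so the aryl esters are untouched.

Step 8
Reactants: 13 4-hydroxybenzaldehyde
Product: 14 4-formylphenyl pivalate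
Conditions: t-BuCOCl, Et3N, 4-(dimethylamino)pyridine (cat.), CH2Cl2, 0 °C → rt
Reagents that add atoms: pivaloyl chloride, CC(C)(C)C(=O)Cl
Why: Phenol esterification; the ester keeps the aldehyde electrophilic and is removed with the ring A esters at the end.

Step 9
Reactants: 12 2-diazo-1-[2-fluoro-5-(2-methylbut-3-en-2-yl)-4,6-bis(pivaloyloxy)phenyl]ethanone; 14 4-formylphenyl pivalate; 15 4-methoxybenzyl alcohol
Product: 17 (2R,3R)-1-[2-fluoro-5-(2-methylbut-3-en-2-yl)-4,6-bis(pivaloyloxy)phenyl]-3-hydroxy-2-[(4-methoxybenzyl)oxy]-3-[4-(pivaloyloxy)phenyl]propan-1-one, via oxonium ylide 16 (not isolated)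
Conditions: Rh2(OAc)4 (2 mol %), 3,3'-bis(2,4,6-triisopropylphenyl)-1,1'-binaphthyl-2,2'-diyl hydrogen phosphate (10 mol %, the enantiomer that delivers the (2R,3R) adduct), 4 Å MS, CH2Cl2, 0 °C; 12 and 15 added over 2 h to 14 (1.5 equiv)
Reagents that add atoms: none
Why: Proposed new method: Rh2(OAc)4 (divalent rhodium) expels dinitrogen from 12 to give an electrophilic acyl carbenoid, and the hydroxyl oxygen of 15 adds to it to give the protic oxonium ylide 16, an enol equivalent centred on C3. The phosphoric acid is expected to hold this enol through its P=O oxygen and the aldehyde 14 through its P–OH in one hydrogen-bonded array, so that C2–C3 bond formation outruns the 1,2-proton shift that would end in plain O–H insertion. The closest known reaction type is the dirhodium and acid co-catalysed three-component coupling of diazo carbonyl compounds, alcohols and aldehydes or imines by aldol- or Mannich-type capture of oxonium ylides; anti and absolute control with an acceptor-only aryl diazomethyl ketone and an aromatic aldehyde is the unproven part. No ring is closed. C3 (the former carbene carbon) and C2 (the former aldehyde carbon) are created together, and both their relative (anti) and absolute configuration are set by the chiral acid, whose 3,3'-aryl groups decide which face of the aldehyde meets which face of the enol. The step needs three-component coupling to win over two-component pathways; slow addition keeps 12 and 15 dilute beside an excess of 14, whose acyloxy group keeps it electrophilic. It also needs the carbenoid not to be trapped internally: the ring A oxygens are esters and poor donors, the vinyl group is out of reach, and the fluorine is inert.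

Step 10
Reactants: 17 (2R,3R)-1-[2-fluoro-5-(2-methylbut-3-en-2-yl)-4,6-bis(pivaloyloxy)phenyl]-3-hydroxy-2-[(4-methoxybenzyl)oxy]-3-[4-(pivaloyloxy)phenyl]propan-1-one
Product: 18 (2R,3R)-3-[(4-methoxybenzyl)oxy]-6-(2-methylbut-3-en-2-yl)-4-oxo-2-[4-(pivaloyloxy)phenyl]chroman-5,7-diyl dipivalate
Conditions: K2CO3, DMF, 0 °C → rt
Reagents that add atoms: none
Why: Intramolecular nucleophilic aromatic substitution (addition–elimination); the alkoxide on the C2 oxygen attacks C8a, which the ortho ketone activates and the two meta acyloxy groups keep electron-poor, and closes the six-membered ring. The C2–O bond is not broken, so C2 is retained, C3 is untouched and both substituents end up equatorial; mild base and low temperature limit retro-aldol cleavage and enolisation.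

Step 11
Reactants: 18 (2R,3R)-3-[(4-methoxybenzyl)oxy]-6-(2-methylbut-3-en-2-yl)-4-oxo-2-[4-(pivaloyloxy)phenyl]chroman-5,7-diyl dipivalate
Product: 19 (2R,3R)-3-hydroxy-6-(2-methylbut-3-en-2-yl)-4-oxo-2-[4-(pivaloyloxy)phenyl]chroman-5,7-diyl dipivalate
Conditions: 2,3-dichloro-5,6-dicyano-1,4-benzoquinone (DDQ), CH2Cl2/pH 7 buffer, 0 °C → rt
Reagents that add atoms: none
Why: Oxidative cleavage of the 4-methoxybenzyl ether (hydride abstraction, then hydrolysis of the oxocarbenium ion); the phenols are still esters and therefore not oxidised, and the monosubstituted alkene is inert to the quinone.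

Step 12
Reactants: 19 (2R,3R)-3-hydroxy-6-(2-methylbut-3-en-2-yl)-4-oxo-2-[4-(pivaloyloxy)phenyl]chroman-5,7-diyl dipivalate
Product: 20 (2R,3R)-3,5,7-trihydroxy-2-(4-hydroxyphenyl)-6-(2-methylbut-3-en-2-yl)chroman-4-one
Conditions: K2CO3, MeOH/THF (degassed), 0 °C, argon; then AcOH
Reagents that add atoms: none
Why: Base-mediated transesterification of three aryl esters, whose phenoxides are good leaving groups; cold, oxygen-free conditions and an acid quench are chosen to avoid ring opening at O1–C2 and oxidation of the α-ketol, and the trans arrangement set earlier is also the thermodynamically preferred one.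

## Compound list

1 | 5-fluorobenzene-1,3-diol | Oc1cc(O)cc(F)c1 | starting material
2 | N-[(2-fluoro-4,6-dihydroxyphenyl)methylidene]-N-methylmethanaminium chloride | C[N+](C)=Cc1c(F)cc(O)cc1O.[Cl-] | intermediate (not isolated)
3 | 2-fluoro-4,6-dihydroxybenzaldehyde | O=Cc1c(F)cc(O)cc1O | intermediate
4 | 3-fluoro-4-formyl-5-hydroxyphenyl pivalate | CC(C)(C)C(=O)Oc1cc(O)c(C=O)c(F)c1 | intermediate
5 | 1-bromo-3-methylbut-2-ene | CC(C)=CCBr | starting material
6 | 3-fluoro-4-formyl-5-[(3-methylbut-2-en-1-yl)oxy]phenyl pivalate | CC(C)=CCOc1cc(OC(=O)C(C)(C)C)cc(F)c1C=O | intermediate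
7 | 3-fluoro-4-formyl-6-(2-methylbut-3-en-2-yl)-5-oxocyclohexa-1,3-dien-1-yl pivalate (racemic at the sp3 ring carbon) | O=CC1=C(F)C=C(OC(=O)C(C)(C)C)C(C(C)(C)C=C)C1=O | intermediate (not isolated)
8 | 5-fluoro-4-formyl-3-hydroxy-2-(2-methylbut-3-en-2-yl)phenyl pivalate | C=CC(C)(C)c1c(OC(=O)C(C)(C)C)cc(F)c(C=O)c1O | intermediate
9 | 2-fluoro-5-(2-methylbut-3-en-2-yl)-4,6-bis(pivaloyloxy)benzaldehyde | C=CC(C)(C)c1c(OC(=O)C(C)(C)C)cc(F)c(C=O)c1OC(=O)C(C)(C)C | intermediate
10 | 2-fluoro-5-(2-methylbut-3-en-2-yl)-4,6-bis(pivaloyloxy)benzoic acid | C=CC(C)(C)c1c(OC(=O)C(C)(C)C)cc(F)c(C(=O)O)c1OC(=O)C(C)(C)C | intermediate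
11 | 2-fluoro-5-(2-methylbut-3-en-2-yl)-4,6-bis(pivaloyloxy)benzoyl chloride | C=CC(C)(C)c1c(OC(=O)C(C)(C)C)cc(F)c(C(=O)Cl)c1OC(=O)C(C)(C)C | intermediate (not isolated)
12 | 2-diazo-1-[2-fluoro-5-(2-methylbut-3-en-2-yl)-4,6-bis(pivaloyloxy)phenyl]ethanone | C=CC(C)(C)c1c(OC(=O)C(C)(C)C)cc(F)c(c1OC(=O)C(C)(C)C)C(=O)C=[N+]=[N-] | intermediate
13 | 4-hydroxybenzaldehyde | O=Cc1ccc(O)cc1 | starting material
14 | 4-formylphenyl pivalate | CC(C)(C)C(=O)Oc1ccc(C=O)cc1 | intermediate
15 | 4-methoxybenzyl alcohol | COc1ccc(CO)cc1 | starting material
16 | 1-[(4-methoxybenzyl)oxonio]-2-[2-fluoro-5-(2-methylbut-3-en-2-yl)-4,6-bis(pivaloyloxy)phenyl]-2-oxoethan-1-ide | C=CC(C)(C)c1c(OC(=O)C(C)(C)C)cc(F)c(c1OC(=O)C(C)(C)C)C(=O)[CH-][OH+]Cc1ccc(OC)cc1 | intermediate (not isolated)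
17 | (2R,3R)-1-[2-fluoro-5-(2-methylbut-3-en-2-yl)-4,6-bis(pivaloyloxy)phenyl]-3-hydroxy-2-[(4-methoxybenzyl)oxy]-3-[4-(pivaloyloxy)phenyl]propan-1-one | C=CC(C)(C)c1c(OC(=O)C(C)(C)C)cc(F)c(c1OC(=O)C(C)(C)C)C(=O)[C@H](OCc1ccc(OC)cc1)[C@@H](c1ccc(OC(=O)C(C)(C)C)cc1)O | intermediate
18 | (2R,3R)-3-[(4-methoxybenzyl)oxy]-6-(2-methylbut-3-en-2-yl)-4-oxo-2-[4-(pivaloyloxy)phenyl]chroman-5,7-diyl dipivalate | C=CC(C)(C)c1c(OC(=O)C(C)(C)C)cc2c(c1OC(=O)C(C)(C)C)C(=O)[C@H](OCc1ccc(OC)cc1)[C@@H](c1ccc(OC(=O)C(C)(C)C)cc1)O2 | intermediate
19 | (2R,3R)-3-hydroxy-6-(2-methylbut-3-en-2-yl)-4-oxo-2-[4-(pivaloyloxy)phenyl]chroman-5,7-diyl dipivalate | C=CC(C)(C)c1c(OC(=O)C(C)(C)C)cc2c(c1OC(=O)C(C)(C)C)C(=O)[C@H](O)[C@@H](c1ccc(OC(=O)C(C)(C)C)cc1)O2 | intermediate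
20 | (2R,3R)-3,5,7-trihydroxy-2-(4-hydroxyphenyl)-6-(2-methylbut-3-en-2-yl)chroman-4-one | C=CC(C)(C)c1c(O)cc2c(c1O)C(=O)[C@H](O)[C@@H](c1ccc(O)cc1)O2 | target

## Step count and least certain steps

Total: 12 steps. Longest linear sequence: 11 steps (1 to 20 through steps 1–7 and 9–12); step 8 is the one-step side branch.

**Step 9 (key step).** The most likely failures are that the 1,2-proton shift of the ylide wins and only the ether of O–H insertion forms, or that facial selectivity at the aldehyde is poor. The reason is that an aromatic aldehyde is a weaker hydrogen-bond acceptor than the imines for which this kind of trapping is best established.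

Fallback (known chemistry): it sets out from 12 and returns at 17.
- 12 is decomposed by Rh2(OAc)4 with 15 alone (ordinary O–H insertion) to give 1-[2-fluoro-5-(2-methylbut-3-en-2-yl)-4,6-bis(pivaloyloxy)phenyl]-2-[(4-methoxybenzyl)oxy]ethanone F1.
- Soft enolisation with Me3SiOTf and Et3N gives (Z)-1-[2-fluoro-5-(2-methylbut-3-en-2-yl)-4,6-bis(pivaloyloxy)phenyl]-2-[(4-methoxybenzyl)oxy]-1-(trimethylsilyloxy)ethene F2. This avoids a free enolate, which could undergo Baker–Venkataraman acyl transfer.
- A Mukaiyama aldol addition of F2 to 14, promoted by SiCl4 and a chiral Lewis base such as (S)-2,2'-bis(diphenylphosphoryl)-1,1'-binaphthyl or its antipode (CH2Cl2, −78 °C), returns to 17 after aqueous work-up. This is an established reaction type for silyl enol ethers and aromatic aldehydes; the anti isomer would be secured by chromatography at 17.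

**Step 10.** The alkoxide may fragment by retro-aldol cleavage, or the ketone may enolise (epimerising C3 or eliminating water) faster than the ring closes. The α-hydrogen is more acidic than the hydroxyl, and the ketone is twisted by its two ortho substituents.

Fallback: it sets out from 17 and returns at 18.
- Silylation (Me3SiCl, imidazole) gives (2R,3R)-1-[2-fluoro-5-(2-methylbut-3-en-2-yl)-4,6-bis(pivaloyloxy)phenyl]-2-[(4-methoxybenzyl)oxy]-3-[4-(pivaloyloxy)phenyl]-3-(trimethylsilyloxy)propan-1-one F3.
- A catalytic amount of anhydrous fluoride (tetrabutylammonium difluorotriphenylsilicate, THF, 0 °C) starts a desilylative arylation in which each ring closure releases the fluoride for the next. No stoichiometric base is present to enolise substrate or product.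

**Step 4.** The dienone may undergo a second [3,3] shift to the para carbon beside fluorine before it tautomerises, giving the normal prenyl isomer. This is a known tendency of tertiary allyl groups on crowded dienones.

Fallback: it sets out from 3 and returns at 9.
- 3 is alkylated only at its unchelated hydroxyl (5, 1 equiv K2CO3, acetone) to give 2-fluoro-6-hydroxy-4-[(3-methylbut-2-en-1-yl)oxy]benzaldehyde F4.
- Its Claisen rearrangement has the para carbon blocked by the formyl group, and is steered to the carbon between the oxygens by the bond fixation of the chelate. It gives 2-fluoro-4,6-dihydroxy-5-(2-methylbut-3-en-2-yl)benzaldehyde F5.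
- Double pivaloylation of F5 gives 9.

**Step 7.** Acylation of the diazo nucleophile by the doubly ortho-substituted acid chloride may be slow, and the acid chloride may be lost to hydrolysis or ketene-type side reactions.

Fallback: it sets out from 11 and returns at 12.
- Iron-catalysed coupling with MeMgBr (Fe(acac)3 cat., THF, −78 °C) gives 1-[2-fluoro-5-(2-methylbut-3-en-2-yl)-4,6-bis(pivaloyloxy)phenyl]ethanone F6.
- Detrifluoroacetylative diazo transfer follows: LiN(SiMe3)2 and CF3CO2CH2CF3 at −78 °C give 4,4,4-trifluoro-1-[2-fluoro-5-(2-methylbut-3-en-2-yl)-4,6-bis(pivaloyloxy)phenyl]butane-1,3-dione F7, and MsN3 with Et3N in aqueous MeCN gives 12. The low temperature is meant to outrun acyl transfer from the ortho ester.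

**Step 12.** Prolonged base may be needed for the hindered C5 ester, and the free α-ketol can then suffer ring opening at O1–C2, epimerisation and air oxidation.

Fallback: it sets out from 18 and returns at 20.
- The esters are cleaved first (K2CO3, MeOH, 0 °C) while O3 is still an ether, so no α-ketol is exposed to base. This gives (2R,3R)-5,7-dihydroxy-2-(4-hydroxyphenyl)-3-[(4-methoxybenzyl)oxy]-6-(2-methylbut-3-en-2-yl)chroman-4-one F8.
- The benzyl ether is then removed without an oxidant by MgBr2·OEt2 and Me2S in CH2Cl2, helped by chelation between the C4 carbonyl and O3.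

Further compounds

F1 | step 9 | 1-[2-fluoro-5-(2-methylbut-3-en-2-yl)-4,6-bis(pivaloyloxy)phenyl]-2-[(4-methoxybenzyl)oxy]ethanone | C=CC(C)(C)c1c(OC(=O)C(C)(C)C)cc(F)c(c1OC(=O)C(C)(C)C)C(=O)COCc1ccc(OC)cc1
F2 | step 9 | (Z)-1-[2-fluoro-5-(2-methylbut-3-en-2-yl)-4,6-bis(pivaloyloxy)phenyl]-2-[(4-methoxybenzyl)oxy]-1-(trimethylsilyloxy)ethene | C=CC(C)(C)c1c(OC(=O)C(C)(C)C)cc(F)c(c1OC(=O)C(C)(C)C)/C(O[Si](C)(C)C)=C/OCc1ccc(OC)cc1
F3 | step 10 | (2R,3R)-1-[2-fluoro-5-(2-methylbut-3-en-2-yl)-4,6-bis(pivaloyloxy)phenyl]-2-[(4-methoxybenzyl)oxy]-3-[4-(pivaloyloxy)phenyl]-3-(trimethylsilyloxy)propan-1-one | C=CC(C)(C)c1c(OC(=O)C(C)(C)C)cc(F)c(c1OC(=O)C(C)(C)C)C(=O)[C@H](OCc1ccc(OC)cc1)[C@@H](c1ccc(OC(=O)C(C)(C)C)cc1)O[Si](C)(C)C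
F4 | step 4 | 2-fluoro-6-hydroxy-4-[(3-methylbut-2-en-1-yl)oxy]benzaldehyde | CC(C)=CCOc1cc(O)c(C=O)c(F)c1
F5 | step 4 | 2-fluoro-4,6-dihydroxy-5-(2-methylbut-3-en-2-yl)benzaldehyde | C=CC(C)(C)c1c(O)cc(F)c(C=O)c1O
F6 | step 7 | 1-[2-fluoro-5-(2-methylbut-3-en-2-yl)-4,6-bis(pivaloyloxy)phenyl]ethanone | C=CC(C)(C)c1c(OC(=O)C(C)(C)C)cc(F)c(C(C)=O)c1OC(=O)C(C)(C)C
F7 | step 7 | 4,4,4-trifluoro-1-[2-fluoro-5-(2-methylbut-3-en-2-yl)-4,6-bis(pivaloyloxy)phenyl]butane-1,3-dione | C=CC(C)(C)c1c(OC(=O)C(C)(C)C)cc(F)c(C(=O)CC(=O)C(F)(F)F)c1OC(=O)C(C)(C)C
F8 | step 12 | (2R,3R)-5,7-dihydroxy-2-(4-hydroxyphenyl)-3-[(4-methoxybenzyl)oxy]-6-(2-methylbut-3-en-2-yl)chroman-4-one | C=CC(C)(C)c1c(O)cc2c(c1O)C(=O)[C@H](OCc1ccc(OC)cc1)[C@@H](c1ccc(O)cc1)O2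
A1 | alternative 1 | (2R,3R)-3-O-(tert-butyldimethylsilyl)-5,7,4'-tris-O-(methoxymethyl)-6-(2-methylbut-3-en-2-yl)aromadendrin | C=CC(C)(C)c1c(OCOC)cc2c(c1OCOC)C(=O)[C@H](O[Si](C)(C)C(C)(C)C)[C@@H](c1ccc(OCOC)cc1)O2
A2 | alternative 1 | 3,5-bis(methoxymethoxy)-4-(2-methylbut-3-en-2-yl)-2-(trimethylsilyl)phenyl trifluoromethanesulfonate | C=CC(C)(C)c1c(OCOC)cc(OS(=O)(=O)C(F)(F)F)c([Si](C)(C)C)c1OCOC
A3 | alternative 1 | methyl (2R,3R)-2-[(tert-butyldimethylsilyl)oxy]-3-hydroxy-3-[4-(methoxymethoxy)phenyl]propanoate | COC(=O)[C@H](O[Si](C)(C)C(C)(C)C)[C@@H](c1ccc(OCOC)cc1)O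
A4 | alternative 1 | 3,5-bis(methoxymethoxy)-4-(2-methylbut-3-en-2-yl)benzyne | C=CC(C)(C)C1=C(OCOC)C#CC=C1OCOC
A5 | alternative 2 | 3,5-bis(methoxymethoxy)-2-(2-methylbut-3-en-2-yl)phenol | C=CC(C)(C)c1c(O)cc(OCOC)cc1OCOC
A6 | alternative 2 | 2-acetyl-3,5-bis(methoxymethoxy)phenyl tert-butyl carbonate | CC(=O)c1c(OC(=O)OC(C)(C)C)cc(OCOC)cc1OCOC
A7 | alternative 2 | 3,5-bis(methoxymethoxy)-6-(propan-2-ylidene)cyclohexa-2,4-dien-1-one | CC(C)=C1C(=O)C=C(OCOC)C=C1OCOC
A8 | alternative 3 | 5,7,4'-tris-O-(methoxymethyl)-6-(2-methylbut-3-en-2-yl)apigenin | C=CC(C)(C)c1c(OCOC)cc2oc(-c3ccc(OCOC)cc3)cc(=O)c2c1OCOC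
A9 | alternative 3 | 2-iodo-3,5-bis(methoxymethoxy)-4-(2-methylbut-3-en-2-yl)phenol | C=CC(C)(C)c1c(OCOC)cc(O)c(I)c1OCOC
A10 | alternative 3 | 1-ethynyl-4-(methoxymethoxy)benzene | C#Cc1ccc(OCOC)cc1
A11 | alternative 3 | 1-[2-hydroxy-4,6-bis(methoxymethoxy)-5-(2-methylbut-3-en-2-yl)phenyl]-3-[4-(methoxymethoxy)phenyl]prop-2-yn-1-one | C=CC(C)(C)c1c(OCOC)cc(O)c(C(=O)C#Cc2ccc(OCOC)cc2)c1OCOC
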